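Both aromatic rings are drawn from 2,4-dihydroxybenzaldehyde. The isoflavan is cut across its pyran ring at C3–C4 and O1–C2. Ring A then appears as an o-quinone methide (O1=C8a–C4a=C4H2, generated from an o-hydroxybenzyl sulfone whose C8 side chain already carries the tertiary alcohol) and ring B as an arylacetaldehyde. The key step is an amine-catalysed formal [4+2] annulation: the chiral enamine adds through its α-carbon (C3) to C4 of the quinone methide and the liberated phenol O1 closes on C2, giving the chroman-2-ol with the C3 stereocentre fixed. The feature exploited is the ortho relationship of O1 and C4 on ring A next to the C3 benzylic stereocentre. Ionic deoxygenation at C2 and desilylation finish the synthesis.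

Key step: step 12

Remark: locants O1, C2, C3, C4, C4a, C5–C8, C8a refer to the chroman core of the target and primed locants to the 3-aryl ring (ring B). The stereocentre C3 of the target is R, since C2 > C1' > C4 > H.

**Ring A fragment**

Step 1
Reactants: 1 2,4-dihydroxybenzaldehyde; 2 prenyl bromide (1-bromo-3-methylbut-2-ene)
Product: 3 2,4-dihydroxy-3-(3-methylbut-2-en-1-yl)benzaldehyde
Conditions: KOH (10 % aq.), 0 °C → rt; then dil. HCl
Reagents that add atoms: none
Why: Nuclear C-prenylation (C-alkylation of the resorcinol dianion), a known reaction of 2,4-dihydroxybenzaldehyde in aqueous alkali, should place the allyl group at C3 between the two phenoxide oxygens, the most nucleophilic ring carbon, the minor 5-prenyl and O-prenyl isomers being removed by chromatography.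

Step 2
Reactants: 3 2,4-dihydroxy-3-(3-methylbut-2-en-1-yl)benzaldehyde
Product: 4 2-hydroxy-3-(3-methylbut-2-en-1-yl)-4-(triisopropylsilyloxy)benzaldehyde
Conditions: TIPSCl, imidazole, DMF, 0 °C → rt
Reagents that add atoms: triisopropylsilyl chloride (TIPSCl), CC(C)[Si](Cl)(C(C)C)C(C)C
Why: Silyl ether formation should occur only at the 4-OH, because the 2-OH is hydrogen-bonded to the formyl group and flanked on both sides (known selectivity for 2,4-dihydroxybenzaldehydes).

Step 3
Reactants: 4 2-hydroxy-3-(3-methylbut-2-en-1-yl)-4-(triisopropylsilyloxy)benzaldehyde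
Product: 5 2-(hydroxymethyl)-6-(3-methylbut-2-en-1-yl)-5-(triisopropylsilyloxy)phenol
Conditions: NaBH4, THF–EtOH, 0 °C
Reagents that add atoms: none
Why: Borohydride reduction of the aldehyde should give the salicyl alcohol, and the robust aryl TIPS ether should survive the short cold contact with alkoxide; the labile product is used directly.

Step 4
Reactants: 5 2-(hydroxymethyl)-6-(3-methylbut-2-en-1-yl)-5-(triisopropylsilyloxy)phenol
Product: 6 2-(3-methylbut-2-en-1-yl)-6-[(4-methylphenyl)sulfonylmethyl]-3-(triisopropylsilyloxy)phenol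
Conditions: sodium p-toluenesulfinate, AcOH–H2O, 40 °C
Reagents that add atoms: sodium p-toluenesulfinate, Cc1ccc(cc1)S(=O)[O-].[Na+]
Why: SN1-type substitution of the electron-rich o-hydroxybenzyl alcohol by sulfinate (S-alkylation, the usual preparation of 2-(tosylmethyl)phenols) should give a bench-stable quinone methide precursor, and acetic acid is too weak to cyclise the prenyl group onto the phenol.

Step 5
Reactants: 6 2-(3-methylbut-2-en-1-yl)-6-[(4-methylphenyl)sulfonylmethyl]-3-(triisopropylsilyloxy)phenol
Product: 7 2-(3-hydroxy-3-methylbutyl)-6-[(4-methylphenyl)sulfonylmethyl]-3-(triisopropylsilyloxy)phenol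
Conditions: Co(acac)2 (20 mol %), PhSiH3, O2 (1 atm), THF, rt
Reagents that add atoms: dioxygen, O=O
Why: Mukaiyama hydration (cobalt hydride hydrogen-atom transfer to the trisubstituted alkene, O2 trapping of the tertiary radical, reduction) should give the Markovnikov tertiary alcohol without the cationic intermediates that would close a 2,2-dimethylchroman, and the resorcinol-type phenol and the sulfone should be inert.

**Ring B fragment**

Step 6
Reactants: 1 2,4-dihydroxybenzaldehyde; 2 prenyl bromide (1-bromo-3-methylbut-2-ene)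
Product: 8 2-hydroxy-4-(3-methylbut-2-en-1-yloxy)benzaldehyde
Conditions: K2CO3, acetone, reflux
Reagents that add atoms: none
Why: Williamson ether synthesis under mild carbonate conditions should alkylate only the more acidic, non-chelated 4-OH (known regioselectivity).

Step 7
Reactants: 8 2-hydroxy-4-(3-methylbut-2-en-1-yloxy)benzaldehyde
Product: 9 2-(tert-butyldimethylsilyloxy)-4-(3-methylbut-2-en-1-yloxy)benzaldehyde
Conditions: TBSCl, imidazole, DMF, rt
Reagents that add atoms: tert-butyldimethylsilyl chloride (TBSCl), CC(C)(C)[Si](C)(C)Cl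
Why: Silyl ether formation at the remaining phenol should break the OH···O=C chelate that would steer the coming rearrangement to C3 and should shield that position sterically.

Step 8
Reactants: 9 2-(tert-butyldimethylsilyloxy)-4-(3-methylbut-2-en-1-yloxy)benzaldehyde
Product: 10 2-(tert-butyldimethylsilyloxy)-4-hydroxy-5-(2-methylbut-3-en-2-yl)benzaldehyde
Conditions: N,N-diethylaniline, 190 °C, sealed tube
Reagents that add atoms: none
Why: The aromatic Claisen rearrangement ([3,3]) of the aryl prenyl ether should deliver the inverted 1,1-dimethylallyl unit to the free ortho carbon C5 rather than to C3, which is wedged between the silyloxy and ether oxygens, and the amine solvent should suppress acid-promoted cyclisation of the product onto its new alkene.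

Step 9
Reactants: 10 2-(tert-butyldimethylsilyloxy)-4-hydroxy-5-(2-methylbut-3-en-2-yl)benzaldehyde
Product: 11 2,4-bis(tert-butyldimethylsilyloxy)-5-(2-methylbut-3-en-2-yl)benzaldehyde
Conditions: TBSOTf, 2,6-lutidine, CH2Cl2, 0 °C
Reagents that add atoms: tert-butyldimethylsilyl triflate (TBSOTf), CC(C)(C)[Si](C)(C)OS(=O)(=O)C(F)(F)F
Why: Silylation with the reactive silyl triflate should cap the phenol that is hindered by the neighbouring tert-alkyl group, which also corrects any silyl scrambling from step 8.

Step 10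
Reactants: 11 2,4-bis(tert-butyldimethylsilyloxy)-5-(2-methylbut-3-en-2-yl)benzaldehyde
Product: 12 2,4-bis(tert-butyldimethylsilyloxy)-5-(2-methylbut-3-en-2-yl)-β-methoxystyrene (E/Z mixture)
Conditions: (methoxymethyl)triphenylphosphonium chloride, KHMDS, THF, −78 → 0 °C
Reagents that add atoms: (methoxymethyl)triphenylphosphonium chloride, COC[P+](c1ccccc1)(c1ccccc1)c1ccccc1.[Cl-]
Why: Wittig methoxymethylenation should homologate the aldehyde by one carbon; the E/Z ratio is irrelevant because both isomers hydrolyse to the same aldehyde.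

Step 11
Reactants: 12 2,4-bis(tert-butyldimethylsilyloxy)-5-(2-methylbut-3-en-2-yl)-β-methoxystyrene
Product: 13 2-[2,4-bis(tert-butyldimethylsilyloxy)-5-(2-methylbut-3-en-2-yl)phenyl]acetaldehyde
Conditions: 2 M HCl (aq.), THF, rt; crude aldehyde used at once
Reagents that add atoms: water, O
Why: Acid-catalysed enol ether hydrolysis should give the arylacetaldehyde, while the aryl silyl ethers and the unactivated terminal alkene should tolerate dilute aqueous acid.

**Union, ring closure and end game**

Step 12
Reactants: 7 2-(3-hydroxy-3-methylbutyl)-6-[(4-methylphenyl)sulfonylmethyl]-3-(triisopropylsilyloxy)phenol; 13 2-[2,4-bis(tert-butyldimethylsilyloxy)-5-(2-methylbut-3-en-2-yl)phenyl]acetaldehyde (1.5 equiv)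
Product: 16 (3R)-3-[2,4-bis(tert-butyldimethylsilyloxy)-5-(2-methylbut-3-en-2-yl)phenyl]-8-(3-hydroxy-3-methylbutyl)-7-(triisopropylsilyloxy)-3,4-dihydro-2H-chromen-2-ol (C2 epimers), via o-quinone methide 14 (not isolated), via open-chain (2R)-aldehyde 15 (not isolated)
Conditions: (R)-α,α-diphenylprolinol trimethylsilyl ether (20 mol %), K2CO3 (powdered), CH2Cl2, 0 °C → rt
Reagents that add atoms: none
Why: Base expels sulfinate from the phenoxide of 7 to give o-quinone methide 14 while the secondary amine condenses with 13 to an (E)-enamine; the enamine α-carbon (C3) adds to the methylene C4 of 14, iminium hydrolysis gives aldehyde 15, and its phenol O1 closes on C2. The closest known reaction type is the aminocatalytic formal [4+2] annulation (Michael addition–hemiacetalisation) of aldehydes, arylacetaldehydes included, with o-quinone methides generated in situ, which gives chroman-2-ols. The pyran ring is closed by 6-exo-trig hemiacetalisation of O1 onto the C2 carbonyl after the intermolecular C3–C4 bond formation. The C3 stereocentre is set by the catalyst: the diphenyl(silyloxy)methyl group of the (R)-pyrrolidine shields the Si face of the enamine α-carbon, so C4 adds to the Re face and gives 3R, whereas C2 forms as an anomeric mixture that step 13 removes. The step needs chemoselectivity for the quinone methide over aldehyde self-aldolisation, which the much higher electrophilicity and low stationary concentration of 14 should secure, and its regiochemistry is unambiguous because C8 is substituted and only one o-quinone methide can form. Immediate lactol closure should take the configurationally labile α-aryl aldehyde out of the enamine equilibrium.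

Step 13
Reactants: 16 (3R)-3-[2,4-bis(tert-butyldimethylsilyloxy)-5-(2-methylbut-3-en-2-yl)phenyl]-8-(3-hydroxy-3-methylbutyl)-7-(triisopropylsilyloxy)-3,4-dihydro-2H-chromen-2-ol
Product: 17 4-[(3R)-3-[2,4-bis(tert-butyldimethylsilyloxy)-5-(2-methylbut-3-en-2-yl)phenyl]-7-(triisopropylsilyloxy)-3,4-dihydro-2H-chromen-8-yl]-2-methylbutan-2-ol
Conditions: Et3SiH (excess), BF3·OEt2, CH2Cl2, −78 → −30 °C
Reagents that add atoms: none
Why: Ionic hydrogenation (Lewis acid ionisation of the anomeric hydroxyl to the cyclic aryloxocarbenium ion and hydride capture at C2 by the silane) should remove the C2 oxygen without opening the ring, and at low temperature hydride transfer should outrun loss of the C3 proton and ionisation of the tertiary alcohol.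

Step 14
Reactants: 17 4-[(3R)-3-[2,4-bis(tert-butyldimethylsilyloxy)-5-(2-methylbut-3-en-2-yl)phenyl]-7-(triisopropylsilyloxy)-3,4-dihydro-2H-chromen-8-yl]-2-methylbutan-2-ol
Product: 18 4-[(3R)-7-hydroxy-8-(3-hydroxy-3-methylbutyl)-3,4-dihydro-2H-chromen-3-yl]-6-(2-methylbut-3-en-2-yl)benzene-1,3-diol (target, CNP0420388.1)
Conditions: TBAF (3.5 equiv), AcOH (3.5 equiv), THF, 0 °C → rt
Reagents that add atoms: none
Why: Fluoride desilylation should cleave the three aryl silyl ethers under buffered, non-acidic conditions that leave the tertiary alcohol, the 1,1-dimethylallyl group and C3 untouched.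

**Compound list**

1 | 2,4-dihydroxybenzaldehyde | O=Cc1ccc(O)cc1O | starting material
2 | prenyl bromide (1-bromo-3-methylbut-2-ene) | CC(C)=CCBr | starting material
3 | 2,4-dihydroxy-3-(3-methylbut-2-en-1-yl)benzaldehyde | O=Cc1ccc(O)c(CC=C(C)C)c1O | intermediate
4 | 2-hydroxy-3-(3-methylbut-2-en-1-yl)-4-(triisopropylsilyloxy)benzaldehyde | O=Cc1ccc(O[Si](C(C)C)(C(C)C)C(C)C)c(CC=C(C)C)c1O | intermediate
5 | 2-(hydroxymethyl)-6-(3-methylbut-2-en-1-yl)-5-(triisopropylsilyloxy)phenol | OCc1ccc(O[Si](C(C)C)(C(C)C)C(C)C)c(CC=C(C)C)c1O | intermediate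
6 | 2-(3-methylbut-2-en-1-yl)-6-[(4-methylphenyl)sulfonylmethyl]-3-(triisopropylsilyloxy)phenol | Cc1ccc(cc1)S(=O)(=O)Cc1ccc(O[Si](C(C)C)(C(C)C)C(C)C)c(CC=C(C)C)c1O | intermediate
7 | 2-(3-hydroxy-3-methylbutyl)-6-[(4-methylphenyl)sulfonylmethyl]-3-(triisopropylsilyloxy)phenol | Cc1ccc(cc1)S(=O)(=O)Cc1ccc(O[Si](C(C)C)(C(C)C)C(C)C)c(CCC(C)(C)O)c1O | intermediate
8 | 2-hydroxy-4-(3-methylbut-2-en-1-yloxy)benzaldehyde | O=Cc1ccc(OCC=C(C)C)cc1O | intermediate
9 | 2-(tert-butyldimethylsilyloxy)-4-(3-methylbut-2-en-1-yloxy)benzaldehyde | O=Cc1ccc(OCC=C(C)C)cc1O[Si](C)(C)C(C)(C)C | intermediate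
10 | 2-(tert-butyldimethylsilyloxy)-4-hydroxy-5-(2-methylbut-3-en-2-yl)benzaldehyde | O=Cc1cc(C(C)(C)C=C)c(O)cc1O[Si](C)(C)C(C)(C)C | intermediate
11 | 2,4-bis(tert-butyldimethylsilyloxy)-5-(2-methylbut-3-en-2-yl)benzaldehyde | O=Cc1cc(C(C)(C)C=C)c(O[Si](C)(C)C(C)(C)C)cc1O[Si](C)(C)C(C)(C)C | intermediate
12 | 2,4-bis(tert-butyldimethylsilyloxy)-5-(2-methylbut-3-en-2-yl)-β-methoxystyrene (E/Z mixture) | COC=Cc1cc(C(C)(C)C=C)c(O[Si](C)(C)C(C)(C)C)cc1O[Si](C)(C)C(C)(C)C | intermediate
13 | 2-[2,4-bis(tert-butyldimethylsilyloxy)-5-(2-methylbut-3-en-2-yl)phenyl]acetaldehyde | O=CCc1cc(C(C)(C)C=C)c(O[Si](C)(C)C(C)(C)C)cc1O[Si](C)(C)C(C)(C)C | intermediate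
14 | o-quinone methide: 2-(3-hydroxy-3-methylbutyl)-6-methylidene-3-(triisopropylsilyloxy)cyclohexa-2,4-dien-1-one (not isolated) | C=C1C=CC(O[Si](C(C)C)(C(C)C)C(C)C)=C(CCC(C)(C)O)C1=O | intermediate
15 | (2R)-2-[2,4-bis(tert-butyldimethylsilyloxy)-5-(2-methylbut-3-en-2-yl)phenyl]-3-[2-hydroxy-3-(3-hydroxy-3-methylbutyl)-4-(triisopropylsilyloxy)phenyl]propanal (not isolated) | O=C[C@H](Cc1ccc(O[Si](C(C)C)(C(C)C)C(C)C)c(CCC(C)(C)O)c1O)c1cc(C(C)(C)C=C)c(O[Si](C)(C)C(C)(C)C)cc1O[Si](C)(C)C(C)(C)C | intermediate
16 | (3R)-3-[2,4-bis(tert-butyldimethylsilyloxy)-5-(2-methylbut-3-en-2-yl)phenyl]-8-(3-hydroxy-3-methylbutyl)-7-(triisopropylsilyloxy)-3,4-dihydro-2H-chromen-2-ol (C2 epimers) | C=CC(C)(C)c1cc([C@@H]2C(O)Oc3c(ccc(O[Si](C(C)C)(C(C)C)C(C)C)c3CCC(C)(C)O)C2)c(O[Si](C)(C)C(C)(C)C)cc1O[Si](C)(C)C(C)(C)C | intermediate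
17 | 4-[(3R)-3-[2,4-bis(tert-butyldimethylsilyloxy)-5-(2-methylbut-3-en-2-yl)phenyl]-7-(triisopropylsilyloxy)-3,4-dihydro-2H-chromen-8-yl]-2-methylbutan-2-ol | C=CC(C)(C)c1cc([C@@H]2COc3c(ccc(O[Si](C(C)C)(C(C)C)C(C)C)c3CCC(C)(C)O)C2)c(O[Si](C)(C)C(C)(C)C)cc1O[Si](C)(C)C(C)(C)C | intermediate
18 | 4-[(3R)-7-hydroxy-8-(3-hydroxy-3-methylbutyl)-3,4-dihydro-2H-chromen-3-yl]-6-(2-methylbut-3-en-2-yl)benzene-1,3-diol | C=CC(C)(C)c1cc([C@@H]2COc3c(ccc(O)c3CCC(C)(C)O)C2)c(O)cc1O | target

**Step count and risks**

Total step count: 14. Longest linear sequence: 9 steps (steps 6–14, from 1 through the ring B fragment).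

Steps most likely to fail:

1. Step 12. The enantiopurity at C3 may erode through reversible enamine formation from the α-aryl aldehyde before the lactol closes, and aldehyde self-aldolisation or quinone methide oligomerisation may compete. The fallback sets out from 7 and 13 and returns at 17. The annulation would be run with achiral pyrrolidine (20 mol %) and K2CO3 to give the racemic lactol F1. Because C3 of F1 equilibrates through the open hydroxy-aldehyde under base, F1 would be submitted to a Ru(II) diphosphine/diamine-catalysed asymmetric hydrogenation under dynamic kinetic resolution (t-BuOK cat., i-PrOH, H2; catalyst antipode chosen to deliver the R alcohol). This carbonyl-selective reduction should give the (2R)-phenol-diol F2 and leave the terminal alkene alone. Mitsunobu cyclodehydration of F2 (PPh3, DIAD, THF, 0 °C) would then close O1–C2 at the primary carbinol and give 17.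

2. Step 13. The oxocarbenium ion may lose the C3 proton (4H-chromene formation and reprotonation would scramble C3), the lactol may be reduced through its open form with ring opening, or the tertiary alcohol may ionise. The fallback sets out from 16 and returns at 17. The lactol 16 would be reduced through its aldehyde tautomer with NaBH4 (EtOH, 0 °C) to the (2R)-phenol-diol F3, and the ring would be re-closed by Mitsunobu etherification (PPh3, DIAD, THF) to 17. Both operations are neutral or basic and do not touch C3 or the tertiary alcohol.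

3. Step 8. The [3,3] shift may show poor regioselectivity between C5 and C3, and thermal loss of the prenyl group or further rearrangement and cyclisation of the ortho-(1,1-dimethylallyl)phenol may intervene. The fallback sets out from 1 and returns at 11, bypassing 8, 9 and 10. Compound 1 would be brominated para to the 2-OH (NBS, MeCN, 0 °C) to 5-bromo-2,4-dihydroxybenzaldehyde F4, and both phenols would be silylated (TBSCl, imidazole, DMF) to 5-bromo-2,4-bis(tert-butyldimethylsilyloxy)benzaldehyde F5. The tert-prenyl group would then be introduced by ligand-controlled γ-selective Suzuki–Miyaura coupling of F5 with 4,4,5,5-tetramethyl-2-(3-methylbut-2-en-1-yl)-1,3,2-dioxaborolane (Pd precatalyst, bulky biarylphosphine, K3PO4, THF–H2O), which should give 11 directly.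

Further compounds
F1 | step 12 | racemic 3-[2,4-bis(tert-butyldimethylsilyloxy)-5-(2-methylbut-3-en-2-yl)phenyl]-8-(3-hydroxy-3-methylbutyl)-7-(triisopropylsilyloxy)-3,4-dihydro-2H-chromen-2-ol | C=CC(C)(C)c1cc(C2C(O)Oc3c(ccc(O[Si](C(C)C)(C(C)C)C(C)C)c3CCC(C)(C)O)C2)c(O[Si](C)(C)C(C)(C)C)cc1O[Si](C)(C)C(C)(C)C
F2 | step 12 | (2R)-2-[2,4-bis(tert-butyldimethylsilyloxy)-5-(2-methylbut-3-en-2-yl)phenyl]-3-[2-hydroxy-3-(3-hydroxy-3-methylbutyl)-4-(triisopropylsilyloxy)phenyl]propan-1-ol | OC[C@H](Cc1ccc(O[Si](C(C)C)(C(C)C)C(C)C)c(CCC(C)(C)O)c1O)c1cc(C(C)(C)C=C)c(O[Si](C)(C)C(C)(C)C)cc1O[Si](C)(C)C(C)(C)C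
F3 | step 13 | (2R)-2-[2,4-bis(tert-butyldimethylsilyloxy)-5-(2-methylbut-3-en-2-yl)phenyl]-3-[2-hydroxy-3-(3-hydroxy-3-methylbutyl)-4-(triisopropylsilyloxy)phenyl]propan-1-ol | OC[C@H](Cc1ccc(O[Si](C(C)C)(C(C)C)C(C)C)c(CCC(C)(C)O)c1O)c1cc(C(C)(C)C=C)c(O[Si](C)(C)C(C)(C)C)cc1O[Si](C)(C)C(C)(C)C
F4 | step 8 | 5-bromo-2,4-dihydroxybenzaldehyde | O=Cc1cc(Br)c(O)cc1O
F5 | step 8 | 5-bromo-2,4-bis(tert-butyldimethylsilyloxy)benzaldehyde | O=Cc1cc(Br)c(O[Si](C)(C)C(C)(C)C)cc1O[Si](C)(C)C(C)(C)C
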